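**Retrosynthetic overview**
- Target flavonol ⇒ the corresponding flavone (tangeretin) by disconnecting the C3–O bond (C3–H hydroxylation through the 2,3-epoxide).
- Tangeretin ⇒ open-chain β-diketone by disconnecting the aryl C8a–O1 bond (dehydrogenative aryl C–H/enol O–H ring closure; this is the key step).
- β-Diketone ⇒ 2,3,4,5-tetramethoxyacetophenone + methyl 4-methoxybenzoate (Claisen condensation).
- Acetophenone ⇒ 1,2,3,4-tetramethoxybenzene (Friedel–Crafts acetylation; the two free positions are equivalent).
- Ring order: A and B rings are bought intact; the pyranone C ring is the only ring formed (step 3); the 3-OH goes on last.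

Assumption: the target has no stereocentre (it is achiral), so no enantiocontrol is needed; 1,2,3,4-tetramethoxybenzene is taken as a catalogue compound.

**Step 1**
Reactants: 1 1,2,3,4-tetramethoxybenzene
Product: 2 1-(2,3,4,5-tetramethoxyphenyl)ethan-1-one
Conditions: Ac2O (1.5 equiv), Bi(OTf)3 (5 mol %), MeNO2, 50 °C
Reagents that add atoms: acetic anhydride, CC(=O)OC(C)=O
Why: Metal-triflate-catalysed Friedel–Crafts acylation; the two free positions of 1 are equivalent so only one ketone can form, the catalytic non-chelating Lewis acid avoids the ortho-demethylation that stoichiometric AlCl3 causes, and the new acyl group deactivates the ring against a second acylation.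

**Step 2**
Reactants: 2 1-(2,3,4,5-tetramethoxyphenyl)ethan-1-one; 3 methyl 4-methoxybenzoate
Product: 4 1-(4-methoxyphenyl)-3-(2,3,4,5-tetramethoxyphenyl)propane-1,3-dione (enolised β-diketone)
Conditions: NaH (2.5 equiv), THF, reflux; then 1 M HCl
Reagents that add atoms: none
Why: Crossed Claisen condensation of the methyl-ketone enolate with a non-enolisable ester, driven by irreversible deprotonation of the β-diketone product (the same bond construction as the industrial avobenzone process).

**Step 3**
Reactants: 4 1-(4-methoxyphenyl)-3-(2,3,4,5-tetramethoxyphenyl)propane-1,3-dione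
Product: 5 5,6,7,8-tetramethoxy-2-(4-methoxyphenyl)-4H-chromen-4-one (tangeretin)
Conditions: graphite anode, Pt cathode, undivided cell, nBu4NBF4 (0.1 M), dry HFIP/CH2Cl2 4:1 (0.02 M), 3 Å MS, constant current 3 mA cm⁻², 2.1–2.2 F mol⁻¹, rt
Reagents that add atoms: none
Why: Proposed new method: anodic dehydrogenative aryl C–H/enol O–H coupling, in which the tetramethoxyaryl ketone ring of 4 (estimated Eox about +1.4–1.5 V vs SCE) is oxidised before the acylated anisole ring (about +1.9 V) to an HFIP-stabilised arene radical cation, the distal enol oxygen of the β-diketone (a vinylogous carboxylic acid held Z across the enol C=C) attacks the only unsubstituted ring carbon C-6′ (para to the 3′-OMe) in a six-membered closure, and loss of H⁺, a second one-electron oxidation and rearomatising deprotonation give the chromone while HFIP is reduced to H2 at the cathode; ipso attack at the OMe-bearing C-2′ is reversible and has no rearomatisation path under net-oxidising conditions, so flux funnels through the C–H position; the closest known reaction types are the anodic dehydrogenative C–O lactonisation of biaryl-2-carboxylic acids to benzocoumarins, the anodic anilide-to-benzoxazole cyclisation and the oxidative ring closure of 2-hydroxybenzophenones to xanthones, whereas a β-diketone enol has not been used as the O-nucleophile to build a flavone in this way.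

**Step 4**
Reactants: 5 5,6,7,8-tetramethoxy-2-(4-methoxyphenyl)-4H-chromen-4-one
Product: 7 3-hydroxy-5,6,7,8-tetramethoxy-2-(4-methoxyphenyl)-4H-chromen-4-one, via tangeretin 2,3-epoxide 6 (not isolated)
Conditions: DMDO (about 0.07 M in acetone, 4 equiv), CH2Cl2, 0 °C → rt, dark, 24–48 h; then p-TsOH·H2O (10 mol %), CH2Cl2, rt
Reagents that add atoms: dimethyldioxirane, CC1(C)OO1
Why: Electrophilic epoxidation of the chromone C2=C3 bond by neutral DMDO, then acid-catalysed opening of the epoxide at the oxocarbenium-stabilised C2 and loss of H-3 gives the 3-hydroxyflavone; the two transient stereocentres of the racemic cis-fused epoxide are erased and the product is achiral.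

**Compound list**
1 | 1,2,3,4-tetramethoxybenzene | COc1ccc(OC)c(OC)c1OC | starting material
2 | 1-(2,3,4,5-tetramethoxyphenyl)ethan-1-one | CC(=O)c1cc(OC)c(OC)c(OC)c1OC | intermediate
3 | methyl 4-methoxybenzoate | COC(=O)c1ccc(OC)cc1 | starting material
4 | 1-(4-methoxyphenyl)-3-(2,3,4,5-tetramethoxyphenyl)propane-1,3-dione | COc1ccc(cc1)C(=O)CC(=O)c1cc(OC)c(OC)c(OC)c1OC | intermediate
5 | 5,6,7,8-tetramethoxy-2-(4-methoxyphenyl)-4H-chromen-4-one (tangeretin) | COc1ccc(cc1)-c1cc(=O)c2c(OC)c(OC)c(OC)c(OC)c2o1 | intermediate
6 | 2,3-epoxy-5,6,7,8-tetramethoxy-2-(4-methoxyphenyl)chroman-4-one (racemic, cis-fused, one enantiomer drawn; not isolated) | COc1ccc(cc1)[C@]23Oc4c(OC)c(OC)c(OC)c(OC)c4C(=O)[C@H]2O3 | intermediate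
7 | 3-hydroxy-5,6,7,8-tetramethoxy-2-(4-methoxyphenyl)-4H-chromen-4-one | COc1ccc(-c2oc3c(OC)c(OC)c(OC)c(OC)c3c(=O)c2O)cc1 | target

**Totals**
Total step count: 4. Longest linear sequence: 4 (1 → 2 → 4 → 5 → 7).

**Steps most likely to fail**

Step 3 (the proposed new anodic ring closure). The risks are over-oxidation of the para-dimethoxy pattern to a 5,8-quinone if water is present, ipso substitution at C-2′, and intermolecular coupling. The fallback uses only known chemistry and installs the ring oxygen before the diketone is built, so the pyranone closes by condensation instead of C–H oxidation. It sets out from 2 and returns at 5. Baeyer–Villiger oxidation of 2 (mCPBA, NaHCO3, CH2Cl2, rt) gives 2,3,4,5-tetramethoxyphenyl acetate F2. Fries rearrangement (BF3·OEt2, AcOH, 80 °C) moves the acetyl group to the only free ring position and gives 1-(2-hydroxy-3,4,5,6-tetramethoxyphenyl)ethan-1-one F3. C-Aroylation of its dianion (LiHMDS 3.5 equiv, 4-methoxybenzoyl chloride, THF, −78 °C → rt) gives 1-(2-hydroxy-3,4,5,6-tetramethoxyphenyl)-3-(4-methoxyphenyl)propane-1,3-dione F4. Cyclodehydration (cat. H2SO4, AcOH, 95 °C) then gives 5.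

Step 4 (DMDO hydroxylation). The chromone double bond is slow to epoxidise and the electron-rich rings may be oxidised competitively by excess dioxirane. The fallback replaces electrophilic oxidation with deprotonative functionalisation; it sets out from 5 and returns at 7. LDA (1.2 equiv, THF, −78 °C) removes H-3 to give 3-lithio-5,6,7,8-tetramethoxy-2-(4-methoxyphenyl)-4H-chromen-4-one F5. Trapping with B(OMe)3 gives dimethyl [5,6,7,8-tetramethoxy-2-(4-methoxyphenyl)-4-oxo-4H-chromen-3-yl]boronate F6. Oxidation in the same pot with H2O2/AcOH (0 °C → rt) gives 7.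

Step 1 (Friedel–Crafts acetylation). The risks are sluggish conversion of the sterically twisted tetramethoxyarene or partial demethylation of the OMe ortho to the new ketone. The fallback replaces electrophilic substitution with directed ortho-metalation; it sets out from 1 and returns at 2. n-BuLi/TMEDA (THF, 0 °C) gives (2,3,4,5-tetramethoxyphenyl)lithium F1, which is acylated with N-methoxy-N-methylacetamide (−78 °C → rt, then aq. NH4Cl) to give 2.

**Further compounds**
F1 | step 1 | (2,3,4,5-tetramethoxyphenyl)lithium | [Li]c1cc(OC)c(OC)c(OC)c1OC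
F2 | step 3 | 2,3,4,5-tetramethoxyphenyl acetate | CC(=O)Oc1cc(OC)c(OC)c(OC)c1OC
F3 | step 3 | 1-(2-hydroxy-3,4,5,6-tetramethoxyphenyl)ethan-1-one | CC(=O)c1c(O)c(OC)c(OC)c(OC)c1OC
F4 | step 3 | 1-(2-hydroxy-3,4,5,6-tetramethoxyphenyl)-3-(4-methoxyphenyl)propane-1,3-dione | COc1ccc(cc1)C(=O)CC(=O)c1c(O)c(OC)c(OC)c(OC)c1OC
F5 | step 4 | 3-lithio-5,6,7,8-tetramethoxy-2-(4-methoxyphenyl)-4H-chromen-4-one | [Li]c1c(-c2ccc(OC)cc2)oc2c(OC)c(OC)c(OC)c(OC)c2c1=O
F6 | step 4 | dimethyl [5,6,7,8-tetramethoxy-2-(4-methoxyphenyl)-4-oxo-4H-chromen-3-yl]boronate | COB(OC)c1c(-c2ccc(OC)cc2)oc2c(OC)c(OC)c(OC)c(OC)c2c1=O
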